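**Assumption (one line):** side-chain carbons of the target are called C1'–C10' counting from the ring; alkali-metal alkoxides that are only protonated or O-alkylated in the same flask count as salt forms of the numbered alcohol and get no number of their own.

## Retrosynthetic overview

1. The dihydropyranone ring is opened last: ring-closing metathesis of the acrylate of a (Z)-allylic, homoallylic alcohol; the Z-alkene comes from an alkyne, and the C6 carbinol from asymmetric allylboration of an ynal.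
2. The C4'/C6'/C8' triol is traced to a β-hydroxy ketone: a hydroxyl-directed 1,3-anti reduction sets C6', and the C7'–C8' bond is the key fragment union, a 1,5-anti boron aldol between a β-PMB-oxy methyl ketone and 3-phenylpropanal.
3. The methyl ketone (C1'–C7') comes from (S)-epichlorohydrin, opened first by lithiated 2-methyl-1,3-dithiane (masked acetyl) and then by acetylide.
4. Ring order: transient oxirane (step 1), protecting 1,3-dioxane (step 7), lactone ring last (step 12); the PMB ether and the acetonide are removed at the end.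

## Route

**Step 1**
Reactants: 1 2-methyl-1,3-dithiane; 2 (S)-epichlorohydrin
Product: 5 2-methyl-2-{[(2S)-oxiran-2-yl]methyl}-1,3-dithiane, via 2-lithio-2-methyl-1,3-dithiane 3 (not isolated), via lithium chlorohydrin alkoxide 4 (not isolated)
Conditions: n-BuLi, THF, −30 → −20 °C, 2 h; then 2, −78 °C → rt
Reagents that add atoms: none
Why: Corey–Seebach umpolung: the lithiated dithiane opens the oxirane of 2 at its CH2 terminus and alkoxide 4 then displaces chloride (intramolecular Williamson closure), so no bond to the stereocentre is broken and the (S)-epoxide results.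

**Step 2**
Reactants: 5 2-methyl-2-{[(2S)-oxiran-2-yl]methyl}-1,3-dithiane
Product: 6 (2R)-1-(2-methyl-1,3-dithian-2-yl)pent-4-yn-2-ol
Conditions: LiC≡CH·H2NCH2CH2NH2, DMSO, 0 °C → rt; then H2O
Reagents that add atoms: lithium acetylide–ethylenediamine complex, [Li]C#C.NCCN
Why: SN2 epoxide opening by acetylide at the unsubstituted carbon leaves the carbinol centre (later C4') untouched; the descriptor becomes R only through CIP priorities.

**Step 3**
Reactants: 6 (2R)-1-(2-methyl-1,3-dithian-2-yl)pent-4-yn-2-ol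
Product: 7 2-{(2R)-2-[(4-methoxybenzyl)oxy]pent-4-yn-1-yl}-2-methyl-1,3-dithiane
Conditions: NaH, PMBCl, Bu4NI (cat.), THF/DMF, 0 °C → rt
Reagents that add atoms: 4-methoxybenzyl chloride, COc1ccc(CCl)cc1
Why: Williamson etherification of the alkoxide (O–H is far more acidic than the alkyne C–H) installs the PMB ether that later directs the aldol.

**Step 4**
Reactants: 7 2-{(2R)-2-[(4-methoxybenzyl)oxy]pent-4-yn-1-yl}-2-methyl-1,3-dithiane
Product: 8 (4R)-4-[(4-methoxybenzyl)oxy]hept-6-yn-2-one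
Conditions: MeI, CaCO3, MeCN/H2O (9:1), 45 °C
Reagents that add atoms: water, O
Why: Alkylative thioacetal hydrolysis (S-methylation, then attack of water) unmasks the methyl ketone under buffered, near-neutral conditions that spare the PMB ether, the alkyne and the β-alkoxy ketone.

**Step 5 (key fragment union)**
Reactants: 8 (4R)-4-[(4-methoxybenzyl)oxy]hept-6-yn-2-one; 9 3-phenylpropanal
Product: 12 (3R,7R)-3-hydroxy-7-[(4-methoxybenzyl)oxy]-1-phenyldec-9-yn-5-one, via dibutylboron enolate 10 (not isolated), via dibutylboron aldolate 11 (not isolated)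
Conditions: Bu2BOTf, i-Pr2NEt, Et2O, −78 °C; then 9, −78 °C; then pH 7 buffer, MeOH, 30% H2O2, 0 °C
Reagents that add atoms: none
Why: Boron-mediated aldol addition: kinetic enolisation on the methyl side, then 1,5-anti induction by the β-PMB-oxy group of the dibutylboron enolate sets the new carbinol (3R) anti to the ether centre, typically with about 10:1 or better selectivity for this substrate class.

**Step 6**
Reactants: 12 (3R,7R)-3-hydroxy-7-[(4-methoxybenzyl)oxy]-1-phenyldec-9-yn-5-one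
Product: 13 (3R,5S,7R)-7-[(4-methoxybenzyl)oxy]-1-phenyldec-9-yne-3,5-diol
Conditions: Me4NBH(OAc)3, MeCN/AcOH (1:1), −30 → −20 °C
Reagents that add atoms: none
Why: Evans–Saksena reduction: the free C3 hydroxyl binds boron and hydride is delivered intramolecularly through a chair transition state, giving the 1,3-anti diol (new centre 5S, syn to the PMB-oxy centre).

**Step 7**
Reactants: 13 (3R,5S,7R)-7-[(4-methoxybenzyl)oxy]-1-phenyldec-9-yne-3,5-diol
Product: 14 (4R,6R)-4-{(2R)-2-[(4-methoxybenzyl)oxy]pent-4-yn-1-yl}-2,2-dimethyl-6-(2-phenylethyl)-1,3-dioxane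
Conditions: Me2C(OMe)2, PPTS (cat.), CH2Cl2, rt
Reagents that add atoms: 2,2-dimethoxypropane, COC(C)(C)OC
Why: Acid-catalysed transketalisation protects the anti-diol as its acetonide without touching a stereocentre (the S→R change at the former C5 is a CIP effect); the acetonide 13C shifts confirm the anti relationship and minor diastereomers are removed by chromatography here.

**Step 8**
Reactants: 14 (4R,6R)-4-{(2R)-2-[(4-methoxybenzyl)oxy]pent-4-yn-1-yl}-2,2-dimethyl-6-(2-phenylethyl)-1,3-dioxane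
Product: 17 (5R)-5-[(4-methoxybenzyl)oxy]-6-[(4R,6R)-2,2-dimethyl-6-(2-phenylethyl)-1,3-dioxan-4-yl]hex-2-ynal, via lithium acetylide 15 (not isolated), via lithium hemiaminal alkoxide 16 (not isolated)
Conditions: n-BuLi, THF, −78 °C; DMF, −78 → 0 °C; then inverse quench into aq. KH2PO4, 0 °C
Reagents that add atoms: N,N-dimethylformamide, CN(C)C=O
Why: Alkyne formylation: the acetylide adds to DMF to give a stable tetrahedral adduct that collapses to the ynal only in the buffered quench, so over-addition cannot occur.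

**Step 9**
Reactants: 17 (5R)-5-[(4-methoxybenzyl)oxy]-6-[(4R,6R)-2,2-dimethyl-6-(2-phenylethyl)-1,3-dioxan-4-yl]hex-2-ynal
Product: 19 (4S,8R)-8-[(4-methoxybenzyl)oxy]-9-[(4R,6R)-2,2-dimethyl-6-(2-phenylethyl)-1,3-dioxan-4-yl]non-1-en-5-yn-4-ol, via diisopinocampheylborinate 18 (not isolated)
Conditions: allylMgBr, (−)-Ipc2BOMe [from (+)-α-pinene], Et2O, −78 °C → rt; then 17, −78 °C; then NaOH, H2O2, rt
Reagents that add atoms: allylmagnesium bromide, C=CC[Mg]Br, delivered through B-allyldiisopinocampheylborane made from it in the flask, C=CCB([C@@H]1C[C@@H]2C[C@H]([C@H]1C)C2(C)C)[C@@H]1C[C@@H]2C[C@H]([C@H]1C)C2(C)C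
Why: Brown asymmetric allylboration through a chair Zimmerman–Traxler transition state is reagent-controlled; this enantiomer of the borane (the one that gives (S)-1-phenylbut-3-en-1-ol from benzaldehyde) delivers the (4S) propargylic alcohol, to be confirmed by Mosher ester analysis.

**Step 10**
Reactants: 19 (4S,8R)-8-[(4-methoxybenzyl)oxy]-9-[(4R,6R)-2,2-dimethyl-6-(2-phenylethyl)-1,3-dioxan-4-yl]non-1-en-5-yn-4-ol
Product: 20 (4S,5Z,8R)-8-[(4-methoxybenzyl)oxy]-9-[(4R,6R)-2,2-dimethyl-6-(2-phenylethyl)-1,3-dioxan-4-yl]nona-1,5-dien-4-ol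
Conditions: H2 (1 atm), Pd/CaCO3 poisoned with Pb(OAc)2, quinoline, EtOAc, rt, stopped at one equivalent of H2
Reagents that add atoms: none
Why: Lindlar semihydrogenation adds H2 syn on the poisoned palladium surface to give the Z-alkene; the alkyne binds much more strongly than the terminal alkene, and the PMB ether is not hydrogenolysed.

**Step 11**
Reactants: 20 (4S,5Z,8R)-8-[(4-methoxybenzyl)oxy]-9-[(4R,6R)-2,2-dimethyl-6-(2-phenylethyl)-1,3-dioxan-4-yl]nona-1,5-dien-4-ol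
Product: 21 (4S,5Z,8R)-8-[(4-methoxybenzyl)oxy]-9-[(4R,6R)-2,2-dimethyl-6-(2-phenylethyl)-1,3-dioxan-4-yl]nona-1,5-dien-4-yl prop-2-enoate
Conditions: acryloyl chloride, Et3N, DMAP (cat.), CH2Cl2, 0 °C
Reagents that add atoms: acryloyl chloride, C=CC(=O)Cl
Why: DMAP-catalysed O-acylation of the secondary allylic alcohol proceeds with retention because no bond to the stereocentre is broken.

**Step 12**
Reactants: 21 (4S,5Z,8R)-8-[(4-methoxybenzyl)oxy]-9-[(4R,6R)-2,2-dimethyl-6-(2-phenylethyl)-1,3-dioxan-4-yl]nona-1,5-dien-4-yl prop-2-enoate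
Product: 22 (6S)-6-{(1Z,4R)-4-[(4-methoxybenzyl)oxy]-5-[(4R,6R)-2,2-dimethyl-6-(2-phenylethyl)-1,3-dioxan-4-yl]pent-1-en-1-yl}-5,6-dihydro-2H-pyran-2-one
Conditions: first-generation Grubbs catalyst RuCl2(PCy3)2(=CHPh) (10 mol %), CH2Cl2 (3 mM), 40 °C
Reagents that add atoms: none
Why: Ring-closing metathesis: the carbene forms on the terminal allyl alkene and closes onto the acrylate to give the six-membered lactone with loss of ethene, whereas closure onto the internal Z-alkene would give only a strained cyclobutene, so that alkene is left intact.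

**Step 13**
Reactants: 22 (6S)-6-{(1Z,4R)-4-[(4-methoxybenzyl)oxy]-5-[(4R,6R)-2,2-dimethyl-6-(2-phenylethyl)-1,3-dioxan-4-yl]pent-1-en-1-yl}-5,6-dihydro-2H-pyran-2-one
Product: 23 (6S)-6-{(1Z,4R)-5-[(4R,6R)-2,2-dimethyl-6-(2-phenylethyl)-1,3-dioxan-4-yl]-4-hydroxypent-1-en-1-yl}-5,6-dihydro-2H-pyran-2-one
Conditions: DDQ, CH2Cl2/pH 7 buffer (10:1), 0 °C → rt
Reagents that add atoms: none
Why: Oxidative PMB ether cleavage (oxidation of the electron-rich benzyl ether to an oxocarbenium ion, hydrolysed by water) is selective; the acetonide, the Z-alkene and the enoate are inert to DDQ.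

**Step 14**
Reactants: 23 (6S)-6-{(1Z,4R)-5-[(4R,6R)-2,2-dimethyl-6-(2-phenylethyl)-1,3-dioxan-4-yl]-4-hydroxypent-1-en-1-yl}-5,6-dihydro-2H-pyran-2-one
Product: 24 (6S)-6-[(1Z,4R,6S,8R)-4,6,8-trihydroxy-10-phenyldec-1-en-1-yl]-5,6-dihydro-2H-pyran-2-one (target)
Conditions: AcOH/H2O (4:1), rt → 40 °C
Reagents that add atoms: none
Why: Mild aqueous acid hydrolysis of the acetonide (the anti-acetonide is strained and labile) frees the triol; the unsaturated lactone tolerates dilute acid and no hydroxyl is placed for oxa-Michael addition.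

## Compound list

1 | 2-methyl-1,3-dithiane | CC1SCCCS1 | starting material
2 | (S)-epichlorohydrin, (2S)-2-(chloromethyl)oxirane | ClC[C@@H]1CO1 | starting material
3 | 2-lithio-2-methyl-1,3-dithiane (not isolated) | [Li]C1(C)SCCCS1 | intermediate
4 | lithium (2S)-1-chloro-3-(2-methyl-1,3-dithian-2-yl)propan-2-olate (not isolated) | ClC[C@@H](O[Li])CC1(C)SCCCS1 | intermediate
5 | 2-methyl-2-{[(2S)-oxiran-2-yl]methyl}-1,3-dithiane | CC1(C[C@H]2CO2)SCCCS1 | intermediate
6 | (2R)-1-(2-methyl-1,3-dithian-2-yl)pent-4-yn-2-ol | C#CC[C@@H](O)CC1(C)SCCCS1 | intermediate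
7 | 2-{(2R)-2-[(4-methoxybenzyl)oxy]pent-4-yn-1-yl}-2-methyl-1,3-dithiane | C#CC[C@@H](OCc1ccc(OC)cc1)CC2(C)SCCCS2 | intermediate
8 | (4R)-4-[(4-methoxybenzyl)oxy]hept-6-yn-2-one | C#CC[C@@H](OCc1ccc(OC)cc1)CC(C)=O | intermediate
9 | 3-phenylpropanal | O=CCCc1ccccc1 | starting material
10 | dibutylboron enolate of 8, dibutyl{[(4R)-4-[(4-methoxybenzyl)oxy]hept-1-en-6-yn-2-yl]oxy}borane (not isolated) | C#CC[C@@H](OCc1ccc(OC)cc1)CC(=C)OB(CCCC)CCCC | intermediate
11 | dibutylboron aldolate, O-dibutylboryl derivative of 12 (not isolated) | C#CC[C@@H](OCc1ccc(OC)cc1)CC(=O)C[C@H](OB(CCCC)CCCC)CCc2ccccc2 | intermediate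
12 | (3R,7R)-3-hydroxy-7-[(4-methoxybenzyl)oxy]-1-phenyldec-9-yn-5-one | C#CC[C@@H](OCc1ccc(OC)cc1)CC(=O)C[C@H](O)CCc2ccccc2 | intermediate
13 | (3R,5S,7R)-7-[(4-methoxybenzyl)oxy]-1-phenyldec-9-yne-3,5-diol (3,5-anti; 5,7-syn) | C#CC[C@@H](OCc1ccc(OC)cc1)C[C@@H](O)C[C@H](O)CCc2ccccc2 | intermediate
14 | (4R,6R)-4-{(2R)-2-[(4-methoxybenzyl)oxy]pent-4-yn-1-yl}-2,2-dimethyl-6-(2-phenylethyl)-1,3-dioxane (anti-acetonide) | C#CC[C@@H](OCc1ccc(OC)cc1)C[C@@H]2C[C@@H](CCc3ccccc3)OC(C)(C)O2 | intermediate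
15 | lithium acetylide of 14 (not isolated) | [Li]C#CC[C@@H](OCc1ccc(OC)cc1)C[C@@H]2C[C@@H](CCc3ccccc3)OC(C)(C)O2 | intermediate
16 | lithium (5R)-1-(dimethylamino)-5-[(4-methoxybenzyl)oxy]-6-[(4R,6R)-2,2-dimethyl-6-(2-phenylethyl)-1,3-dioxan-4-yl]hex-2-yn-1-olate, both C1 epimers (not isolated) | CN(C)C(O[Li])C#CC[C@@H](OCc1ccc(OC)cc1)C[C@@H]2C[C@@H](CCc3ccccc3)OC(C)(C)O2 | intermediate
17 | (5R)-5-[(4-methoxybenzyl)oxy]-6-[(4R,6R)-2,2-dimethyl-6-(2-phenylethyl)-1,3-dioxan-4-yl]hex-2-ynal | O=CC#CC[C@@H](OCc1ccc(OC)cc1)C[C@@H]2C[C@@H](CCc3ccccc3)OC(C)(C)O2 | intermediate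
18 | O-diisopinocampheylboryl derivative of 19 (not isolated) | C=CC[C@H](OB([C@@H]1C[C@@H]2C[C@H]([C@H]1C)C2(C)C)[C@@H]1C[C@@H]2C[C@H]([C@H]1C)C2(C)C)C#CC[C@@H](OCc1ccc(OC)cc1)C[C@@H]2C[C@@H](CCc3ccccc3)OC(C)(C)O2 | intermediate
19 | (4S,8R)-8-[(4-methoxybenzyl)oxy]-9-[(4R,6R)-2,2-dimethyl-6-(2-phenylethyl)-1,3-dioxan-4-yl]non-1-en-5-yn-4-ol | C=CC[C@H](O)C#CC[C@@H](OCc1ccc(OC)cc1)C[C@@H]2C[C@@H](CCc3ccccc3)OC(C)(C)O2 | intermediate
20 | (4S,5Z,8R)-8-[(4-methoxybenzyl)oxy]-9-[(4R,6R)-2,2-dimethyl-6-(2-phenylethyl)-1,3-dioxan-4-yl]nona-1,5-dien-4-ol | C=CC[C@H](O)/C=C\C[C@@H](OCc1ccc(OC)cc1)C[C@@H]2C[C@@H](CCc3ccccc3)OC(C)(C)O2 | intermediate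
21 | (4S,5Z,8R)-8-[(4-methoxybenzyl)oxy]-9-[(4R,6R)-2,2-dimethyl-6-(2-phenylethyl)-1,3-dioxan-4-yl]nona-1,5-dien-4-yl prop-2-enoate | C=CC[C@H](OC(=O)C=C)/C=C\C[C@@H](OCc1ccc(OC)cc1)C[C@@H]2C[C@@H](CCc3ccccc3)OC(C)(C)O2 | intermediate
22 | (6S)-6-{(1Z,4R)-4-[(4-methoxybenzyl)oxy]-5-[(4R,6R)-2,2-dimethyl-6-(2-phenylethyl)-1,3-dioxan-4-yl]pent-1-en-1-yl}-5,6-dihydro-2H-pyran-2-one | O=C1C=CC[C@@H](/C=C\C[C@@H](OCc2ccc(OC)cc2)C[C@@H]3C[C@@H](CCc4ccccc4)OC(C)(C)O3)O1 | intermediate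
23 | (6S)-6-{(1Z,4R)-5-[(4R,6R)-2,2-dimethyl-6-(2-phenylethyl)-1,3-dioxan-4-yl]-4-hydroxypent-1-en-1-yl}-5,6-dihydro-2H-pyran-2-one | O=C1C=CC[C@@H](/C=C\C[C@@H](O)C[C@@H]2C[C@@H](CCc3ccccc3)OC(C)(C)O2)O1 | intermediate
24 | (6S)-6-[(1Z,4R,6S,8R)-4,6,8-trihydroxy-10-phenyldec-1-en-1-yl]-5,6-dihydro-2H-pyran-2-one | O=C1C=CC[C@@H](/C=C\C[C@@H](O)C[C@@H](O)C[C@H](O)CCc2ccccc2)O1 | target

## Summary

Total step count: 14. Longest linear sequence: 14 steps (from 1 and 2; aldehyde 9 enters at step 5).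

Stereocentres: C4' comes from 2 (steps 1–2), C8' from the aldol (step 5), C6' from the directed reduction (step 6), ring C6 from the allylboration (step 9), and the Z-alkene from step 10.

**Three steps most likely to fail**

Step 6 (1,3-anti reduction). Me4NBH(OAc)3 may give only about 10:1 anti:syn, and the diol epimers are hard to separate. Fallback, setting out from 12: an Evans–Tishchenko reduction with SmI2 (0.3 equiv) and PhCHO (4 equiv) in THF at −10 °C, in which the hemiacetal of the C3 hydroxyl bound to trivalent samarium delivers hydride intramolecularly. This gives the anti-diol monoester (3R,5R,7R)-5-hydroxy-7-[(4-methoxybenzyl)oxy]-1-phenyldec-9-yn-3-yl benzoate F1, usually with more than 50:1 anti selectivity (the 5R label is a CIP effect, the spatial arrangement being that of 13). Methanolysis with K2CO3 in MeOH at rt removes the benzoate and comes back to the route at 13.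

Step 9 (allylboration of the ynal). A few percent of the C4 epimer would be almost inseparable because the other stereocentres are remote. Fallback, setting out from 17: add allylMgBr (THF, −78 °C) without stereocontrol to give the epimeric alcohol mixture (4RS,8R)-8-[(4-methoxybenzyl)oxy]-9-[(4R,6R)-2,2-dimethyl-6-(2-phenylethyl)-1,3-dioxan-4-yl]non-1-en-5-yn-4-ol F2. Oxidise it with Dess–Martin periodinane and NaHCO3 (CH2Cl2, 0 °C) to the ynone (8R)-8-[(4-methoxybenzyl)oxy]-9-[(4R,6R)-2,2-dimethyl-6-(2-phenylethyl)-1,3-dioxan-4-yl]non-1-en-5-yn-4-one F3, used at once because the β,γ-unsaturated ketone can slip into conjugation. Noyori asymmetric transfer hydrogenation with RuCl[(S,S)-TsDPEN](p-cymene) in i-PrOH at rt, which gives (S)-propargylic alcohols from ynones in high ee, comes back to the route at 19.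

Step 10 (semihydrogenation beside a terminal alkene). Over-reduction of the allyl group gives a propyl by-product that cannot be removed, and the later metathesis must also tolerate the Z-alkene. Fallback, setting out from 19: postpone the reduction. Acylate with acryloyl chloride, Et3N and DMAP (CH2Cl2, 0 °C) to the enyne acrylate (4S,8R)-8-[(4-methoxybenzyl)oxy]-9-[(4R,6R)-2,2-dimethyl-6-(2-phenylethyl)-1,3-dioxan-4-yl]non-1-en-5-yn-4-yl prop-2-enoate F4. Close the ring with first-generation Grubbs catalyst RuCl2(PCy3)2(=CHPh) (CH2Cl2, 40 °C) to the alkynyl lactone (6S)-6-{(4R)-4-[(4-methoxybenzyl)oxy]-5-[(4R,6R)-2,2-dimethyl-6-(2-phenylethyl)-1,3-dioxan-4-yl]pent-1-yn-1-yl}-5,6-dihydro-2H-pyran-2-one F5. Then reduce the alkyne with H2 over Pd/CaCO3 poisoned with Pb(OAc)2 and quinoline, where only the alkyne and a conjugated disubstituted alkene compete; this comes back to the route at 22.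

## Further compounds

F1 | step 6 | (3R,5R,7R)-5-hydroxy-7-[(4-methoxybenzyl)oxy]-1-phenyldec-9-yn-3-yl benzoate | C#CC[C@@H](OCc1ccc(OC)cc1)C[C@@H](O)C[C@H](OC(=O)c2ccccc2)CCc3ccccc3
F2 | step 9 | (4RS,8R)-8-[(4-methoxybenzyl)oxy]-9-[(4R,6R)-2,2-dimethyl-6-(2-phenylethyl)-1,3-dioxan-4-yl]non-1-en-5-yn-4-ol (C4 epimer mixture) | C=CCC(O)C#CC[C@@H](OCc1ccc(OC)cc1)C[C@@H]2C[C@@H](CCc3ccccc3)OC(C)(C)O2
F3 | step 9 | (8R)-8-[(4-methoxybenzyl)oxy]-9-[(4R,6R)-2,2-dimethyl-6-(2-phenylethyl)-1,3-dioxan-4-yl]non-1-en-5-yn-4-one | C=CCC(=O)C#CC[C@@H](OCc1ccc(OC)cc1)C[C@@H]2C[C@@H](CCc3ccccc3)OC(C)(C)O2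
F4 | step 10 | (4S,8R)-8-[(4-methoxybenzyl)oxy]-9-[(4R,6R)-2,2-dimethyl-6-(2-phenylethyl)-1,3-dioxan-4-yl]non-1-en-5-yn-4-yl prop-2-enoate | C=CC[C@H](OC(=O)C=C)C#CC[C@@H](OCc1ccc(OC)cc1)C[C@@H]2C[C@@H](CCc3ccccc3)OC(C)(C)O2
F5 | step 10 | (6S)-6-{(4R)-4-[(4-methoxybenzyl)oxy]-5-[(4R,6R)-2,2-dimethyl-6-(2-phenylethyl)-1,3-dioxan-4-yl]pent-1-yn-1-yl}-5,6-dihydro-2H-pyran-2-one | O=C1C=CC[C@@H](C#CC[C@@H](OCc2ccc(OC)cc2)C[C@@H]3C[C@@H](CCc4ccccc4)OC(C)(C)O3)O1
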